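**Plan**

- Cuts, in retrosynthetic order: (a) the silyl ether O–Si bond; (b) the bond from the quaternary carbon of the enolised cyclohexanetrione to the prenyl CH2; (c) the bond from the exocyclic CH2 to the ring carbon of the (then aromatic) acylphloroglucinol; (d) the aryl–acyl bond; (e) in the cyclopentane, the ring CH2–CH(isopropenyl) bond and the CH(CH2Ar)–C(OH)(CH3) bond together.
- Enabling feature: in the cyclopentane the tertiary carbinol carbon (CH3, OH) is β to the exocyclic CH2 carbon, an aldol retron once that carbon is a carboxyl carbon, and the ring unit CH2–CH2–C(OH)CH3 is the skeleton of methyl vinyl ketone. The five-membered ring is therefore the (3+2) sum of Cα–Cβ of 4-methylpenta-2,4-dienal (as a carbene-bound homoenolate) and C=C–C=O of methyl vinyl ketone.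
- Forward order: dienal; carbene-catalysed (3+2) annulation to the cyclopentane (β-lactone, then methyl ester); silyl ether; aldehyde. Separately, Friedel–Crafts acylation of 2-methylphloroglucinol. The halves are joined by reductive alkylation, the aromatic ring is dearomatised last by C-prenylation, and the silyl group is removed.
- Stereochemistry: the isopropenyl-bearing carbon comes from the chiral carbene, and its two ring neighbours are relayed from it in the same event. The sec-butyl centre comes from (R)-2-methylbutanoic acid. The quaternary ring carbon comes from a chiral palladium catalyst.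

Key step: step 2

Assumption: the target is one of several interconverting enol tautomers of the triketone and descriptors refer to the drawn form; (R)-2-methylbutanoic acid and both enantiomers of the two chiral catalysts are taken as purchasable; the sense of induction in step 2 is assigned by analogy, and the mirror-image catalyst would be used if a first run shows the opposite sense; step 7 is written for the ligand enantiomer that gives 15.

**Route**

Step 1
Reactants: 1 methacrolein (2-methylprop-2-enal); 2 (triphenylphosphoranylidene)acetaldehyde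
Product: 3 (2E)-4-methylpenta-2,4-dienal
Conditions: 1 (3 equiv), toluene, 80 °C, sealed vessel; distillation
Reagents that add atoms: none
Why: Wittig olefination with the stabilised formyl ylide should give the (E)-enal selectively, and the excess of volatile 1 limits a second homologation.

Step 2
Reactants: 3 (2E)-4-methylpenta-2,4-dienal; 4 methyl vinyl ketone (but-3-en-2-one)
Product: 6 methyl (1R,2S,5S)-2-hydroxy-2-methyl-5-(prop-1-en-2-yl)cyclopentane-1-carboxylate, via bicyclic β-lactone 5 (not isolated)
Conditions: (5aS,10bR)-2-mesityl-5a,10b-dihydro-4H,6H-indeno[2,1-b][1,2,4]triazolo[4,3-d][1,4]oxazin-2-ium chloride (10 mol %), DBU (15 mol %), 4 (2 equiv), slow addition of 3, ClCH2CH2Cl, 0 °C to rt; then MeOH, NaOMe (0.2 equiv), 0 °C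
Reagents that add atoms: methanol, CO
Why: Proposed new method: the carbene adds to the aldehyde of 3 and the resulting conjugated enaminol (homoenolate equivalent) attacks the unsubstituted alkene terminus of 4 through its β-carbon, the azolium enol so formed closes the cyclopentane by a 5-(enolexo)-exo-trig aldol addition to the methyl ketone, and the tertiary alkoxide then acylates itself (4-exo-trig) on the acyl azolium, which frees the carbene and gives the cis-fused β-lactone 5 that methoxide opens at the acyl carbon to 6. The closest known reaction type is the carbene-catalysed homoenolate annulation of enals with chalcones or 4-oxoenoates (Michael addition, aldol, lactonisation; in methanol it stops at methyl 2-hydroxycyclopentanecarboxylates), but a β-unsubstituted alkyl vinyl ketone and a 2,4-dienal have not been shown as partners, hence the label. The isopropenyl-bearing stereocentre is set by the chiral aminoindanol backbone of the carbene, which shields one face of the enaminol β-carbon; the carboxyl-bearing carbon is set trans to it in the aldol transition state and, being α to a carbonyl, can also equilibrate to this more stable arrangement; the carbinol carbon is set with oxygen cis to the carboxyl carbon because only this aldolate can lactonise and release the catalyst while the other reverts by retro-aldol. The step needs β-carbon (homoenolate) reactivity in preference to acyl-anion addition, β-protonation and attack through the δ-carbon of the dienal, and this is secured by the N-mesityl triazolium carbene with an amidine base in an aprotic solvent, by the unhindered and highly electrophilic CH2 terminus of 4, and by the fact that only the β-adduct places the enol and the ketone in the 1,5-relationship that allows five-membered ring closure and turnover. Slow addition of 3 to an excess of 4 keeps the dienal from reacting with itself, and methanol is added only after the annulation so that protonation of the homoenolate cannot compete.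

Step 3
Reactants: 6 methyl (1R,2S,5S)-2-hydroxy-2-methyl-5-(prop-1-en-2-yl)cyclopentane-1-carboxylate
Product: 7 methyl (1R,2S,5S)-2-methyl-5-(prop-1-en-2-yl)-2-[(triethylsilyl)oxy]cyclopentane-1-carboxylate
Conditions: Et3SiOTf, 2,6-lutidine, CH2Cl2, −78 to 0 °C
Reagents that add atoms: triethylsilyl trifluoromethanesulfonate, CC[Si](CC)(CC)OS(=O)(=O)C(F)(F)F
Why: Silylation of a hindered tertiary alcohol with a silyl triflate and a hindered pyridine base is standard and should block retro-aldol cleavage and dehydration in the following steps.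

Step 4
Reactants: 7 methyl (1R,2S,5S)-2-methyl-5-(prop-1-en-2-yl)-2-[(triethylsilyl)oxy]cyclopentane-1-carboxylate
Product: 8 (1R,2S,5S)-2-methyl-5-(prop-1-en-2-yl)-2-[(triethylsilyl)oxy]cyclopentane-1-carbaldehyde
Conditions: iBu2AlH (1.2 equiv), CH2Cl2, −78 °C; aq. potassium sodium tartrate
Reagents that add atoms: none
Why: Partial reduction of a hindered ester by iBu2AlH at −78 °C should stop at the aluminium hemiacetal, which gives the aldehyde on hydrolysis, and the α-stereocentre already sits in its more stable arrangement trans to both neighbouring carbon substituents.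

Step 5
Reactants: 9 (2R)-2-methylbutanoic acid; 10 2-methylbenzene-1,3,5-triol (2-methylphloroglucinol)
Product: 12 (2R)-2-methyl-1-(2,4,6-trihydroxy-3-methylphenyl)butan-1-one, via (2R)-2-methylbutanoyl chloride 11 (not isolated)
Conditions: (COCl)2, DMF (cat.), CH2Cl2, 0 °C to rt; then 10, AlCl3 (3.5 equiv), CH2Cl2/MeNO2, 0 °C to rt; aq. HCl
Reagents that add atoms: none
Why: Friedel–Crafts C-acylation of the highly activated triol should occur at one of its two equivalent free ring positions, and the acid chloride is made and used without base at or below room temperature so that the α-stereocentre from the chiral pool is kept.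

Step 6
Reactants: 8 (1R,2S,5S)-2-methyl-5-(prop-1-en-2-yl)-2-[(triethylsilyl)oxy]cyclopentane-1-carbaldehyde; 12 (2R)-2-methyl-1-(2,4,6-trihydroxy-3-methylphenyl)butan-1-one
Product: 13 (2R)-2-methyl-1-[2,4,6-trihydroxy-3-methyl-5-({(1R,2S,5S)-2-methyl-5-(prop-1-en-2-yl)-2-[(triethylsilyl)oxy]cyclopentyl}methyl)phenyl]butan-1-one
Conditions: 12 (1.2 equiv), L-proline (20 mol %), diethyl 2,6-dimethyl-1,4-dihydropyridine-3,5-dicarboxylate (Hantzsch ester, 1.3 equiv), CH2Cl2/EtOH, 30 °C
Reagents that add atoms: none
Why: In this three-component reductive alkylation, amine-catalysed Knoevenagel-type condensation at the only unsubstituted ring carbon of 12 should give an ortho-quinone methide that the dihydropyridine reduces by conjugate hydride transfer, as is well known for cyclic 1,3-diones and phenolic CH-acids, and no stereocentre is formed.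

Step 7
Reactants: 13 (2R)-2-methyl-1-[2,4,6-trihydroxy-3-methyl-5-({(1R,2S,5S)-2-methyl-5-(prop-1-en-2-yl)-2-[(triethylsilyl)oxy]cyclopentyl}methyl)phenyl]butan-1-one; 14 3-methylbut-2-en-1-yl acetate (prenyl acetate)
Product: 15 (6R)-3,5-dihydroxy-6-methyl-2-[(2R)-2-methylbutanoyl]-6-(3-methylbut-2-en-1-yl)-4-({(1R,2S,5S)-2-methyl-5-(prop-1-en-2-yl)-2-[(triethylsilyl)oxy]cyclopentyl}methyl)cyclohexa-2,4-dien-1-one
Conditions: Pd2(dba)3·CHCl3 (2.5 mol %), trans-N,N'-bis[2-(diphenylphosphino)benzoyl]cyclohexane-1,2-diamine (7.5 mol %, the enantiomer that delivers the 6R centre), 14 (1.1 equiv), Et3N (1.2 equiv), THF, 0 °C to rt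
Reagents that add atoms: none
Why: In this Tsuji–Trost dearomative C-allylation the phenolate should attack the unsubstituted terminus of the 1,1-dimethylallyl palladium complex through the methyl-bearing ring carbon (less hindered than the carbon carrying the bulky cyclopentylmethyl group, O-allylation being reversible under zerovalent palladium catalysis), and the chiral pocket of the C2-symmetric diphosphine selects the ring face as in known palladium-catalysed asymmetric allylic dearomatisations of phenols and naphthols, so the quaternary centre is set by the catalyst.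

Step 8
Reactants: 15 (6R)-3,5-dihydroxy-6-methyl-2-[(2R)-2-methylbutanoyl]-6-(3-methylbut-2-en-1-yl)-4-({(1R,2S,5S)-2-methyl-5-(prop-1-en-2-yl)-2-[(triethylsilyl)oxy]cyclopentyl}methyl)cyclohexa-2,4-dien-1-one
Product: 16 (6R)-3,5-dihydroxy-4-{[(1R,2S,5S)-2-hydroxy-2-methyl-5-(prop-1-en-2-yl)cyclopentyl]methyl}-6-methyl-2-[(2R)-2-methylbutanoyl]-6-(3-methylbut-2-en-1-yl)cyclohexa-2,4-dien-1-one
Conditions: HF·pyridine, pyridine, THF, 0 °C to rt
Reagents that add atoms: none
Why: Buffered fluoride cleavage of the tertiary silyl ether should leave the alkenes, the enolised triketone and all stereocentres untouched.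

**Compound list**

1 | methacrolein (2-methylprop-2-enal) | C=C(C)C=O | starting material
2 | (triphenylphosphoranylidene)acetaldehyde | O=CC=P(c1ccccc1)(c1ccccc1)c1ccccc1 | starting material
3 | (2E)-4-methylpenta-2,4-dienal | C=C(C)/C=C/C=O | intermediate
4 | methyl vinyl ketone (but-3-en-2-one) | C=CC(C)=O | starting material
5 | (1R,2S,5S)-5-methyl-2-(prop-1-en-2-yl)-6-oxabicyclo[3.2.0]heptan-7-one | C=C(C)[C@H]1CC[C@]2(C)OC(=O)[C@H]12 | intermediate
6 | methyl (1R,2S,5S)-2-hydroxy-2-methyl-5-(prop-1-en-2-yl)cyclopentane-1-carboxylate | C=C(C)[C@H]1CC[C@](C)(O)[C@@H]1C(=O)OC | intermediate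
7 | methyl (1R,2S,5S)-2-methyl-5-(prop-1-en-2-yl)-2-[(triethylsilyl)oxy]cyclopentane-1-carboxylate | C=C(C)[C@H]1CC[C@](C)(O[Si](CC)(CC)CC)[C@@H]1C(=O)OC | intermediate
8 | (1R,2S,5S)-2-methyl-5-(prop-1-en-2-yl)-2-[(triethylsilyl)oxy]cyclopentane-1-carbaldehyde | C=C(C)[C@H]1CC[C@](C)(O[Si](CC)(CC)CC)[C@@H]1C=O | intermediate
9 | (2R)-2-methylbutanoic acid | CC[C@@H](C)C(=O)O | starting material
10 | 2-methylbenzene-1,3,5-triol | Cc1c(O)cc(O)cc1O | starting material
11 | (2R)-2-methylbutanoyl chloride | CC[C@@H](C)C(Cl)=O | intermediate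
12 | (2R)-2-methyl-1-(2,4,6-trihydroxy-3-methylphenyl)butan-1-one | CC[C@@H](C)C(=O)c1c(O)cc(O)c(C)c1O | intermediate
13 | (2R)-2-methyl-1-[2,4,6-trihydroxy-3-methyl-5-({(1R,2S,5S)-2-methyl-5-(prop-1-en-2-yl)-2-[(triethylsilyl)oxy]cyclopentyl}methyl)phenyl]butan-1-one | C=C(C)[C@H]1CC[C@](C)(O[Si](CC)(CC)CC)[C@@H]1Cc1c(O)c(C)c(O)c(C(=O)[C@H](C)CC)c1O | intermediate
14 | 3-methylbut-2-en-1-yl acetate | CC(C)=CCOC(C)=O | starting material
15 | (6R)-3,5-dihydroxy-6-methyl-2-[(2R)-2-methylbutanoyl]-6-(3-methylbut-2-en-1-yl)-4-({(1R,2S,5S)-2-methyl-5-(prop-1-en-2-yl)-2-[(triethylsilyl)oxy]cyclopentyl}methyl)cyclohexa-2,4-dien-1-one | C=C(C)[C@H]1CC[C@](C)(O[Si](CC)(CC)CC)[C@@H]1CC1=C(O)[C@@](C)(CC=C(C)C)C(=O)C(C(=O)[C@H](C)CC)=C1O | intermediate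
16 | (6R)-3,5-dihydroxy-4-{[(1R,2S,5S)-2-hydroxy-2-methyl-5-(prop-1-en-2-yl)cyclopentyl]methyl}-6-methyl-2-[(2R)-2-methylbutanoyl]-6-(3-methylbut-2-en-1-yl)cyclohexa-2,4-dien-1-one | C=C(C)[C@H]1CC[C@](C)(O)[C@@H]1CC1=C(O)[C@@](C)(CC=C(C)C)C(=O)C(C(=O)[C@H](C)CC)=C1O | target

**Count**

Total steps: 8. Longest linear sequence: 7 steps (steps 1, 2, 3, 4, 6, 7, 8); step 5 is a one-step branch.

**Steps most likely to fail, with fallbacks**

1. Step 2 (proposed new method). What may go wrong: carbene-initiated oligomerisation of the vinyl ketone, reaction of the dienal-derived intermediate as an acyl anion or through its δ-carbon, or weak enantiocontrol with so small an acceptor. The fallback uses known reaction types and the chiral pool instead of catalysis. It sets out not from a numbered compound but from purchased (S)-(−)-limonene F1 and comes back to the route at 5. mCPBA (CH2Cl2, 0 °C) should epoxidise the more electron-rich ring alkene to (4S)-limonene 1,2-oxide F2 (cis/trans mixture, of no consequence). H5IO6 in THF/water should cleave it to (3S)-6-oxo-3-(prop-1-en-2-yl)heptanal F3. NaClO2/NaH2PO4/2-methylbut-2-ene should oxidise this to (3S)-6-oxo-3-(prop-1-en-2-yl)heptanoic acid F4. Nucleophile-catalysed aldol-lactonisation of F4 (2-bromo-1-propylpyridinium triflate, 4-pyrrolidinopyridine, iPr2NEt, CH2Cl2) should then close the cyclopentane and the β-lactone in one operation to 5, the existing stereocentre directing its substituent trans to the lactone carbonyl. Methanolysis as in the second stage of step 2 gives 6.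

2. Step 7. What may go wrong: poor facial selectivity at the nearly symmetric phenolate carbon, competing C-allylation at the other alkylated ring carbon, or attack at the substituted allyl terminus. The fallback replaces catalyst control by alkylation without stereocontrol followed by separation. It sets out from 13 and comes back at 15. 1-Bromo-3-methylbut-2-ene with NaOMe in MeOH at −10 °C (the classical gem-dialkylation of acylphloroglucinols) should give 15 together with its epimer at the quaternary carbon, (6S)-3,5-dihydroxy-6-methyl-2-[(2R)-2-methylbutanoyl]-6-(3-methylbut-2-en-1-yl)-4-({(1R,2S,5S)-2-methyl-5-(prop-1-en-2-yl)-2-[(triethylsilyl)oxy]cyclopentyl}methyl)cyclohexa-2,4-dien-1-one F5. The two diastereomers would be separated by preparative HPLC.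

3. Step 6. What may go wrong: sluggish condensation of the hindered α-branched aldehyde with the acyl-deactivated phenol, β-elimination of silanol through the enamine, or trapping of the quinone methide by a second phenol. The fallback forms the same CH2–aryl bond by sp3–sp2 cross-coupling instead of carbonyl condensation. It sets out from 7 and 12 and comes back at 13.
   - Alkyl partner: LiAlH4 (Et2O, 0 °C) should reduce 7 to [(1S,2S,5S)-2-methyl-5-(prop-1-en-2-yl)-2-(triethylsilyloxy)cyclopentyl]methanol F6. I2/PPh3/imidazole should convert it into triethyl{[(1S,2R,3S)-2-(iodomethyl)-1-methyl-3-(prop-1-en-2-yl)cyclopentyl]oxy}silane F7. Zn dust/LiCl in THF should insert to give {[(1R,2S,5S)-2-methyl-5-(prop-1-en-2-yl)-2-(triethylsilyloxy)cyclopentyl]methyl}zinc iodide F8.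
   - Aryl partner: NBS (MeCN, 0 °C) should brominate the free ring position of 12 to (2R)-1-(3-bromo-2,4,6-trihydroxy-5-methylphenyl)-2-methylbutan-1-one F9. Ac2O/pyridine/DMAP should give its triacetate, 4-bromo-6-methyl-2-[(2R)-2-methylbutanoyl]benzene-1,3,5-triyl triacetate F10.
   - Coupling: Negishi coupling of F8 with F10 (Pd(OAc)2, SPhos, THF, 50 °C) should give 2-methyl-4-[(2R)-2-methylbutanoyl]-6-({(1R,2S,5S)-2-methyl-5-(prop-1-en-2-yl)-2-[(triethylsilyl)oxy]cyclopentyl}methyl)benzene-1,3,5-triyl triacetate F11. K2CO3 in MeOH should then remove the three aryl acetates without touching the tertiary silyl ether, giving 13.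

Further compounds
F1 | step 2 | (S)-(−)-limonene [(4S)-1-methyl-4-(prop-1-en-2-yl)cyclohex-1-ene], purchased | CC1=CC[C@H](CC1)C(C)=C
F2 | step 2 | (4S)-limonene 1,2-oxide (cis/trans mixture) | CC12OC1C[C@H](CC2)C(C)=C
F3 | step 2 | (3S)-6-oxo-3-(prop-1-en-2-yl)heptanal | O=CC[C@H](CCC(C)=O)C(C)=C
F4 | step 2 | (3S)-6-oxo-3-(prop-1-en-2-yl)heptanoic acid | OC(=O)C[C@H](CCC(C)=O)C(C)=C
F5 | step 7 | (6S)-3,5-dihydroxy-6-methyl-2-[(2R)-2-methylbutanoyl]-6-(3-methylbut-2-en-1-yl)-4-({(1R,2S,5S)-2-methyl-5-(prop-1-en-2-yl)-2-[(triethylsilyl)oxy]cyclopentyl}methyl)cyclohexa-2,4-dien-1-one | C=C(C)[C@H]1CC[C@](C)(O[Si](CC)(CC)CC)[C@@H]1CC1=C(O)[C@](C)(CC=C(C)C)C(=O)C(C(=O)[C@H](C)CC)=C1O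
F6 | step 6 | [(1S,2S,5S)-2-methyl-5-(prop-1-en-2-yl)-2-(triethylsilyloxy)cyclopentyl]methanol | C=C(C)[C@H]1CC[C@](C)(O[Si](CC)(CC)CC)[C@@H]1CO
F7 | step 6 | triethyl{[(1S,2R,3S)-2-(iodomethyl)-1-methyl-3-(prop-1-en-2-yl)cyclopentyl]oxy}silane | C=C(C)[C@H]1CC[C@](C)(O[Si](CC)(CC)CC)[C@@H]1CI
F8 | step 6 | {[(1R,2S,5S)-2-methyl-5-(prop-1-en-2-yl)-2-(triethylsilyloxy)cyclopentyl]methyl}zinc iodide | C=C(C)[C@H]1CC[C@](C)(O[Si](CC)(CC)CC)[C@@H]1C[Zn]I
F9 | step 6 | (2R)-1-(3-bromo-2,4,6-trihydroxy-5-methylphenyl)-2-methylbutan-1-one | CC[C@@H](C)C(=O)c1c(O)c(Br)c(O)c(C)c1O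
F10 | step 6 | 4-bromo-6-methyl-2-[(2R)-2-methylbutanoyl]benzene-1,3,5-triyl triacetate | CC[C@@H](C)C(=O)c1c(OC(C)=O)c(Br)c(OC(C)=O)c(C)c1OC(C)=O
F11 | step 6 | 2-methyl-4-[(2R)-2-methylbutanoyl]-6-({(1R,2S,5S)-2-methyl-5-(prop-1-en-2-yl)-2-[(triethylsilyl)oxy]cyclopentyl}methyl)benzene-1,3,5-triyl triacetate | C=C(C)[C@H]1CC[C@](C)(O[Si](CC)(CC)CC)[C@@H]1Cc1c(OC(C)=O)c(C)c(OC(C)=O)c(C(=O)[C@H](C)CC)c1OC(C)=O
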